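The α-methylene-γ-butyrolactone is read as a 4-methylideneoxolane whose O–CH2 carbon (lactone C2) is oxidised last. In that ring the O1–C5(γ) pair is a former aldehyde C=O. C4H2, C3, its exocyclic CH2 and C2 together form a trimethylenemethane unit. One palladium-catalysed (3+2) step therefore makes the C4–C5 and O1–C2 bonds, closes the ring and sets the γ-stereocentre. The precursor is the E-configured 3-methylpent-3-enal bearing an oxygen at C5. This oxygen is carried as a TBDPS ether. The coumarin, itself an acceptor and a leaving group under Pd(0), enters later by Mitsunobu etherification after a Sharpless epoxidation.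

Key step: step 5

Remarks on the chemistry
- Target as read: lactone C5 (γ) is S, and oxirane CH and oxirane C(CH3) are both R. CH2OAr and the lactonyl-CH2 are trans on the oxirane, which requires an E-alkene precursor.
- Spectator choice: the O-substituent at C5 of the enal takes no part in the key step and is TBDPS, for three reasons. A 7-coumarinyl allyl ether would be ionised by Pd(0). The coumarin C3=C4 enoate is a classical acceptor for the Pd–TMM dipole. The aryloxide would also be expelled by 1,6-elimination from the dienolate of the aldehyde. The C6 enal skeleton, the two bonds formed and the ring closed are unchanged.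
- Assumption: the ligand antipode that directs the TMM carbon to the Si face of the aldehyde is identified in a short screen, and the configuration is checked on alcohol 14.
- Containment of risk: the epoxidation in step 7 is reagent-controlled. Any minor enantiomer from step 5 therefore becomes a diastereomer of 15 that chromatography can remove.
- Descriptor note: oxolane C2 is R in 13 and 14 and S in 15, 17 and 18. Only the CIP ranking of the side chain changes, not the geometry.
- Compound 1 is a catalogue item. If needed, it is one silylation away from 3-butyn-1-ol.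

Step 1
Reactants: 1 tert-butyl(but-3-yn-1-yloxy)dimethylsilane; 2 trimethylaluminium; 3 paraformaldehyde (formaldehyde source)
Product: 6 (2E)-5-[(tert-butyldimethylsilyl)oxy]-3-methylpent-2-en-1-ol, via alkenylalane 4 (not isolated), via lithium alanate 5 (not isolated)
Conditions: Me3Al (2 equiv), Cp2ZrCl2 (0.2 equiv), CH2Cl2, 0 °C to rt; concentrate; n-BuLi (1 equiv), hexane–THF, −78 to 0 °C; (CH2O)n, rt; aq Rochelle salt
Reagents that add atoms: trimethylaluminium (2), C[Al](C)C; formaldehyde from paraformaldehyde (3), C=O
Why: Zirconium-catalysed Negishi carboalumination adds CH3 and Al syn across the terminal alkyne with aluminium at the terminus (4, E geometry fixed here), and the more nucleophilic alanate 5 is hydroxymethylated by formaldehyde with retention of alkene geometry, the TBS ether being tolerated by the organoaluminium medium.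

Step 2
Reactants: 6 (2E)-5-[(tert-butyldimethylsilyl)oxy]-3-methylpent-2-en-1-ol
Product: 7 tert-butyl({(3E)-5-[(tert-butyldiphenylsilyl)oxy]-3-methylpent-3-en-1-yl}oxy)dimethylsilane
Conditions: TBDPSCl, imidazole, CH2Cl2, 0 °C to rt
Reagents that add atoms: tert-butyl(chloro)diphenylsilane, CC(C)(C)[Si](Cl)(c1ccccc1)c1ccccc1
Why: Imidazole-promoted silylation of a primary allylic alcohol, with TBDPS chosen because it survives the acid of step 3, is no leaving group for Pd(0) and is not expelled from the dienolate of the later aldehyde.

Step 3
Reactants: 7 tert-butyl({(3E)-5-[(tert-butyldiphenylsilyl)oxy]-3-methylpent-3-en-1-yl}oxy)dimethylsilane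
Product: 8 (3E)-5-[(tert-butyldiphenylsilyl)oxy]-3-methylpent-3-en-1-ol
Conditions: CSA (10 mol %), MeOH–CH2Cl2 (1:1), 0 °C
Reagents that add atoms: none
Why: Selective acid-catalysed methanolysis, in which the primary TBS ether is solvolysed far faster than the bulkier, acid-resistant primary TBDPS ether.

Step 4
Reactants: 8 (3E)-5-[(tert-butyldiphenylsilyl)oxy]-3-methylpent-3-en-1-ol
Product: 9 (3E)-5-[(tert-butyldiphenylsilyl)oxy]-3-methylpent-3-enal
Conditions: Dess–Martin periodinane, NaHCO3, CH2Cl2, 0 °C to rt; short silica plug, used at once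
Reagents that add atoms: none
Why: Dess–Martin oxidation runs under near-neutral, amine-free conditions, so the homoallylic alcohol should give the β,γ-unsaturated aldehyde without migration of the E-alkene into conjugation, provided 9 is buffered, kept cold and used immediately.

Step 5
Reactants: 9 (3E)-5-[(tert-butyldiphenylsilyl)oxy]-3-methylpent-3-enal; 10 2-[(trimethylsilyl)methyl]allyl acetate
Product: 13 tert-butyl({(2E)-3-methyl-4-[(2R)-4-methylideneoxolan-2-yl]but-2-en-1-yl}oxy)diphenylsilane, via palladium TMM zwitterion 11 (not isolated), via allylpalladium alkoxide 12 (not isolated)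
Conditions: Pd(dba)2 (5 mol %), chiral BINOL-derived 2,5-diarylpyrrolidine phosphoramidite L* (10 mol %), In(acac)3 (10 mol %), 10 (1.6 equiv), toluene, rt to 40 °C
Reagents that add atoms: 2-[(trimethylsilyl)methyl]allyl acetate (10), C=C(C[Si](C)(C)C)COC(C)=O
Why: Proposed new method: Pd(0) ionises the allylic acetate of 10 and the released acetate removes the silyl group, giving zwitterion 11, whose carbanionic CH2 adds to the In(III)-activated C=O of 9 to form the oxolane C2–C3 bond and alkoxide 12. The closest known reaction type is the palladium–TMM (3+2) cycloaddition to aldehydes, established in racemic form for enolisable aliphatic aldehydes with tin or indium co-catalysts and in enantioselective form with chiral phosphoramidites only for aryl aldehydes, so enantiocontrol on a β,γ-unsaturated aliphatic aldehyde is the extrapolation. The single ring closes stepwise by intramolecular O-allylation, the alkoxide of 12 displacing palladium from the allyl terminus in a 5-exo-tet sense (O1–C5 bond) and leaving the exocyclic methylene at C4. The only new stereocentre, oxolane C2, is fixed in the C–C bond-forming event by the chiral pocket of the ligand on the TMM-bound palladium, the antipode being chosen for attack on the Si face of the aldehyde to give 2R. The step needs carbonyl addition to outrun α-deprotonation of 9, and it needs palladium to ionise nothing except 10. The substrate secures this through a silyl ether that is no leaving group, an unactivated trisubstituted alkene that is no acceptor, the absence of the coumarin, and Lewis-acid activation of the carbonyl at mild temperature.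

Step 6
Reactants: 13 tert-butyl({(2E)-3-methyl-4-[(2R)-4-methylideneoxolan-2-yl]but-2-en-1-yl}oxy)diphenylsilane
Product: 14 (2E)-3-methyl-4-[(2R)-4-methylideneoxolan-2-yl]but-2-en-1-ol
Conditions: TBAF, THF, 0 °C to rt
Reagents that add atoms: none
Why: Fluoride-induced desilylation driven by Si–F bond formation, to which the ether ring, both alkenes and the stereocentre are inert.

Step 7
Reactants: 14 (2E)-3-methyl-4-[(2R)-4-methylideneoxolan-2-yl]but-2-en-1-ol
Product: 15 [(2R,3R)-3-methyl-3-{[(2S)-4-methylideneoxolan-2-yl]methyl}oxiran-2-yl]methanol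
Conditions: Ti(OiPr)4 (10 mol %), D-(−)-diethyl tartrate (12 mol %), t-BuOOH (decane, 2 equiv), 4 Å MS, CH2Cl2, −20 °C
Reagents that add atoms: tert-butyl hydroperoxide, CC(C)(C)OO
Why: Sharpless asymmetric epoxidation is directed by the allylic hydroxyl, so only the trisubstituted alkene reacts (the exocyclic methylene has no directing OH), and D-(−)-tartrate sets both oxirane centres as 2R,3R by reagent control as for geraniol-type substrates, the E geometry becoming the trans relation of CH2OH and the oxolanylmethyl group.

Step 8
Reactants: 15 [(2R,3R)-3-methyl-3-{[(2S)-4-methylideneoxolan-2-yl]methyl}oxiran-2-yl]methanol; 16 7-hydroxy-8-methoxycoumarin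
Product: 17 8-methoxy-7-{[(2R,3R)-3-methyl-3-{[(2S)-4-methylideneoxolan-2-yl]methyl}oxiran-2-yl]methoxy}-2H-chromen-2-one
Conditions: PPh3, DIAD, THF, 0 °C to rt
Reagents that add atoms: 7-hydroxy-8-methoxycoumarin (16), COc1c(O)ccc2ccc(=O)oc12
Why: Mitsunobu etherification, in which the acidic phenol replaces the activated primary hydroxyl by SN2 at the CH2 carbon, so no stereocentre is touched and no base is present that could trigger Payne migration or open the coumarin lactone.

Step 9
Reactants: 17 8-methoxy-7-{[(2R,3R)-3-methyl-3-{[(2S)-4-methylideneoxolan-2-yl]methyl}oxiran-2-yl]methoxy}-2H-chromen-2-one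
Product: 18 8-methoxy-7-{[(2R,3R)-3-methyl-3-{[(2S)-4-methylidene-5-oxooxolan-2-yl]methyl}oxiran-2-yl]methoxy}-2H-chromen-2-one (target)
Conditions: CrO3 (15 equiv), pyridine (30 equiv), CH2Cl2, rt; filtration through Celite–silica
Reagents that add atoms: chromium trioxide, O=[Cr](=O)=O
Why: Collins-type chromium(VI)–pyridine allylic oxidation, a known way from methylideneoxolanes to α-methylene-γ-butyrolactones, attacks the only C–H bonds that are both allylic and α to oxygen (oxolane C5H2) because the former trisubstituted alkene is now an epoxide, and the non-acidic medium should spare epoxide, aryl ether, coumarin and all stereocentres.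

Compound list
1 | tert-butyl(but-3-yn-1-yloxy)dimethylsilane | C#CCCO[Si](C)(C)C(C)(C)C | starting material
2 | trimethylaluminium | C[Al](C)C | starting material
3 | paraformaldehyde (written as formaldehyde) | C=O | starting material
4 | (E)-alkenyl(dimethyl)alane from 1 | CC(C)(C)[Si](C)(C)OCC/C(C)=C/[Al](C)C | intermediate (not isolated)
5 | lithium (E)-alkenyl(butyl)dimethylalanate | CC(C)(C)[Si](C)(C)OCC/C(C)=C/[Al-](C)(C)CCCC.[Li+] | intermediate (not isolated)
6 | (2E)-5-[(tert-butyldimethylsilyl)oxy]-3-methylpent-2-en-1-ol | CC(C)(C)[Si](C)(C)OCC/C(C)=C/CO | intermediate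
7 | tert-butyl({(3E)-5-[(tert-butyldiphenylsilyl)oxy]-3-methylpent-3-en-1-yl}oxy)dimethylsilane | CC(C)(C)[Si](C)(C)OCC/C(C)=C/CO[Si](c1ccccc1)(c1ccccc1)C(C)(C)C | intermediate
8 | (3E)-5-[(tert-butyldiphenylsilyl)oxy]-3-methylpent-3-en-1-ol | OCC/C(C)=C/CO[Si](c1ccccc1)(c1ccccc1)C(C)(C)C | intermediate
9 | (3E)-5-[(tert-butyldiphenylsilyl)oxy]-3-methylpent-3-enal | O=CC/C(C)=C/CO[Si](c1ccccc1)(c1ccccc1)C(C)(C)C | intermediate (key-step precursor)
10 | 2-[(trimethylsilyl)methyl]allyl acetate | C=C(C[Si](C)(C)C)COC(C)=O | starting material
11 | palladium–trimethylenemethane zwitterion (ligands omitted, η3-allyl drawn in σ-form) | C=C([CH2-])C[Pd+] | intermediate (not isolated)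
12 | (R)-alkoxide carrying the π-allylpalladium unit (ligands omitted, σ-form) | C=C(C[Pd+])C[C@@H](C/C(C)=C/CO[Si](c1ccccc1)(c1ccccc1)C(C)(C)C)[O-] | intermediate (not isolated)
13 | tert-butyl({(2E)-3-methyl-4-[(2R)-4-methylideneoxolan-2-yl]but-2-en-1-yl}oxy)diphenylsilane | C=C1C[C@@H](C/C(C)=C/CO[Si](c2ccccc2)(c2ccccc2)C(C)(C)C)OC1 | intermediate (key-step product)
14 | (2E)-3-methyl-4-[(2R)-4-methylideneoxolan-2-yl]but-2-en-1-ol | C=C1C[C@@H](C/C(C)=C/CO)OC1 | intermediate
15 | [(2R,3R)-3-methyl-3-{[(2S)-4-methylideneoxolan-2-yl]methyl}oxiran-2-yl]methanol | C=C1C[C@@H](C[C@@]2(C)O[C@@H]2CO)OC1 | intermediate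
16 | 7-hydroxy-8-methoxycoumarin (daphnetin 8-methyl ether) | COc1c(O)ccc2ccc(=O)oc12 | starting material
17 | 8-methoxy-7-{[(2R,3R)-3-methyl-3-{[(2S)-4-methylideneoxolan-2-yl]methyl}oxiran-2-yl]methoxy}-2H-chromen-2-one | C=C1C[C@@H](C[C@@]2(C)O[C@@H]2COc2ccc3ccc(=O)oc3c2OC)OC1 | intermediate
18 | 8-methoxy-7-{[(2R,3R)-3-methyl-3-{[(2S)-4-methylidene-5-oxooxolan-2-yl]methyl}oxiran-2-yl]methoxy}-2H-chromen-2-one | C=C1C[C@@H](C[C@@]2(C)O[C@@H]2COc2ccc3ccc(=O)oc3c2OC)OC1=O | target

Total step count: 9. Longest linear sequence: 9 steps (1 to 18).

Steps most likely to fail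

Step 5 (labelled step).
- What may go wrong: proton transfer from the acidic α-CH2 of 9 to the basic zwitterion. This consumes the donor by protodesilylation and lets the alkene of 9 slip into conjugation. Enantioface discrimination may also be weak for a slim aliphatic aldehyde.
- Fallback: known chemistry that makes the same two bonds one after the other, setting out from 9. A Keck-type catalytic asymmetric allylation is run with 2-(chloromethyl)allyltributylstannane and (S)-BINOL/Ti(OiPr)4 in CH2Cl2 at −20 °C. (S)-BINOL is the antipode expected to send the allyl group to the Si face. This should give (4R,6E)-8-[(tert-butyldiphenylsilyl)oxy]-2-(chloromethyl)-6-methylocta-1,6-dien-4-ol F1. Treatment with NaH in THF closes the ring by intramolecular Williamson etherification, and the route is rejoined at 13.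

Step 9.
- What may go wrong: incomplete or unselective C–H oxidation (attack at the ring C3 methylene, allylic transposition). Chromium salts may open the epoxide, and material may be lost on the chromium residues.
- Fallback: the carbonyl arrives with the four-carbon unit, so no C–H bond has to be oxidised. The sequence sets out from 9.
  - A chromium-catalysed enantioselective Nozaki–Hiyama–Kishi-type 2-(ethoxycarbonyl)allylation uses ethyl 2-(bromomethyl)acrylate, catalytic CrCl2, a chiral carbazole bis(oxazoline) ligand (antipode for Si-face addition) and Mn as terminal reductant.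
  - This should give ethyl (4R,6E)-8-[(tert-butyldiphenylsilyl)oxy]-4-hydroxy-6-methyl-2-methylideneoct-6-enoate F2.
  - Catalytic TsOH lactonises it to (5R)-5-{(2E)-4-[(tert-butyldiphenylsilyl)oxy]-2-methylbut-2-en-1-yl}-3-methylideneoxolan-2-one F3.
  - HF·pyridine frees (5R)-5-[(2E)-4-hydroxy-2-methylbut-2-en-1-yl]-3-methylideneoxolan-2-one F4.
  - Sharpless epoxidation with D-(−)-diethyl tartrate gives (5S)-5-{[(2R,3R)-3-(hydroxymethyl)-2-methyloxiran-2-yl]methyl}-3-methylideneoxolan-2-one F5.
  - Mitsunobu etherification with 16 rejoins the route at 18.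

Step 8.
- What may go wrong: slow coupling of the phenol flanked by the ortho-methoxy group. Opening of the activated epoxide by phenoxide, or alkylation of the hydrazide, could then take over.
- Fallback: the order of etherification and epoxidation is inverted and the epoxidation method changes, setting out from 14. Mitsunobu etherification of the simple allylic alcohol with 16 gives 8-methoxy-7-({(2E)-3-methyl-4-[(2R)-4-methylideneoxolan-2-yl]but-2-en-1-yl}oxy)-2H-chromen-2-one F6. A Shi epoxidation follows (D-fructose-derived ketone, Oxone, carbonate buffer, MeCN–dimethoxymethane, 0 °C). It should oxidise the more electron-rich trisubstituted alkene ahead of the 1,1-disubstituted alkene and the coumarin enoate. The R,R sense is the usual one for E-trisubstituted alkenes with this ketone. The route is rejoined at 17.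

Further compounds
F1 | step 5 | (4R,6E)-8-[(tert-butyldiphenylsilyl)oxy]-2-(chloromethyl)-6-methylocta-1,6-dien-4-ol | C=C(CCl)C[C@@H](C/C(C)=C/CO[Si](c1ccccc1)(c1ccccc1)C(C)(C)C)O
F2 | step 9 | ethyl (4R,6E)-8-[(tert-butyldiphenylsilyl)oxy]-4-hydroxy-6-methyl-2-methylideneoct-6-enoate | C=C(C[C@@H](C/C(C)=C/CO[Si](c1ccccc1)(c1ccccc1)C(C)(C)C)O)C(=O)OCC
F3 | step 9 | (5R)-5-{(2E)-4-[(tert-butyldiphenylsilyl)oxy]-2-methylbut-2-en-1-yl}-3-methylideneoxolan-2-one | C=C1C[C@@H](C/C(C)=C/CO[Si](c2ccccc2)(c2ccccc2)C(C)(C)C)OC1=O
F4 | step 9 | (5R)-5-[(2E)-4-hydroxy-2-methylbut-2-en-1-yl]-3-methylideneoxolan-2-one | C=C1C[C@@H](C/C(C)=C/CO)OC1=O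
F5 | step 9 | (5S)-5-{[(2R,3R)-3-(hydroxymethyl)-2-methyloxiran-2-yl]methyl}-3-methylideneoxolan-2-one | C=C1C[C@@H](C[C@@]2(C)O[C@@H]2CO)OC1=O
F6 | step 8 | 8-methoxy-7-({(2E)-3-methyl-4-[(2R)-4-methylideneoxolan-2-yl]but-2-en-1-yl}oxy)-2H-chromen-2-one | C=C1C[C@@H](C/C(C)=C/COc2ccc3ccc(=O)oc3c2OC)OC1
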